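One minute of the blue run was the unit I reckoned in, because the asked flasks have the charges of starting material and partner that blue had and differ from it in initiator and temperature.

| setting | ochre | blue | theta | gamma | zeta | beta |
|---|---|---|---|---|---|---|
| starting material | 0.50 M | 0.50 M | 0.50 M | 0.50 M | 0.50 M | 0.50 M |
| partner | 0.50 M | 0.50 M | 0.500 M | 0.500 M | 0.500 M | 0.500 M |
| initiator | 1.9 mM | 14 mM | 10 mM | 2.5 mM | 20 mM | 5.0 mM |
| temperature | 65 °C | 76 °C | 70 °C | 70 °C | 70 °C | 70 °C |
| remark | run made earlier | run made earlier |  |  |  |  |
| time |  |  | 15 min | 15 min | 15 min | 15 min |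

| run | time / min | target / % | starting material / % |
|---|---|---|---|
| ochre | 1.33 | 4.7 | 94.5 |
| ochre | 2.00 | 7.1 | 93.1 |
| ochre | 3.00 | 9.9 | 90.4 |
| ochre | 4.00 | 12.5 | 87.0 |
| ochre | 6.00 | 18.6 | 80.8 |
| ochre | 10.0 | 30.3 | 70.1 |
| ochre | 15.0 | 41.9 | 58.8 |
| blue | 1.33 | 26.4 | 74.0 |
| blue | 2.00 | 37.2 | 62.3 |
| blue | 3.00 | 49.4 | 51.3 |
| blue | 4.00 | 58.6 | 40.6 |
| blue | 6.00 | 72.1 | 28.8 |
| blue | 10.0 | 85.1 | 16.4 |
| blue | 15.0 | 90.5 | 8.8 |

(scatter of a reading: 0.5 percentage points)

* the flasks by amount of target, in percent of the starting material charged, highest first, at 15 min (theta / gamma / zeta / beta)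
* the amount of target, in percent of the starting material charged of the flask you put first, at 15 min
* the amount of target, in percent of the starting material charged of the flask you put last, at 15 min

- the numbers in the tables scatter by 0.5 percentage points (one standard deviation)

Ochre lost starting material with an apparent first-order constant of 0.0354 /min up to its last reading, and blue with 0.222 /min up to 3.00 min, two windows that end at similar conversion, with 58.8% and 51.3% left. Their ratio of 6.27 is smaller than the initiator ratio of 7.37, and I expected no slowing from warmth, so I took the rate to follow the square root of initiator, as for chains ended in pairs. That left a factor of 2.32 for the temperature, an apparent activation energy of 74.9 kJ/mol. Zeta then came to 11.4 min of blue minutes, my estimate of the time blue needs to go as far as zeta goes in 15 min; this is what kineticists call a normalised time scale. Gamma came to 4.04 min. At one temperature and time, blue minutes rise with initiator, and blue's target rises with time, so I ordered the flasks by initiator.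

I turned blue minutes into target in two ways. A fixed constant gave gamma 59.3%, and blue's own table gave 58.6% at 4.00 min, so the two agreed and I trusted that figure. For zeta they parted: the constant gave 92.1%, while the table, read between 85.1% at 10.0 min and 90.5% at 15.0 min, gave 86.9%. The constant was the one that cheated, since blue's average constant over its whole run had sunk to 0.162 /min, and the table carries that slowing with it, so I committed to the table.

The forecast, above my figure at the top, gave zeta > theta > beta > gamma, with 89% (84% to 93%) and 59% (54% to 63%), and in its words: “More initiator gives more target.”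

The flasks gave zeta > theta > beta > gamma, with zeta at 88.1% and gamma at 59.1%.

    2 first chain carrier → ended chains A (k = 3.80 × 10⁶ /M/s, Ea = 29.0 kJ/mol)
    starting material + second chain carrier → by-product + first chain carrier (k = 51000 /M/s, Ea = 26.0 kJ/mol)
    2 second chain carrier → ended chains B (k = 9.00 × 10⁷ /M/s, Ea = 10.0 kJ/mol)
    initiator → 2 initiating radical (k = 9.57 × 10⁻⁴ /min, Ea = 113 kJ/mol)
    partner + first chain carrier ⇌ target + second chain carrier (K = 1.10, k = 38500 /M/s, Ea = 38.0 kJ/mol, ΔH = −51.0 kJ/mol)
    starting material + initiating radical → capped initiator + first chain carrier (k = 7.94 × 10⁵ /M/s, Ea = 14.0 kJ/mol)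
    (constants at 70 °C)

Zeta's 11.4 min of blue minutes had read 1.2 percentage points below what zeta gave. I applied the same reckoning to zeta's charge and time at 55 °C, which lies below both earlier temperatures, so the activation energy was stretched beyond its runs. The colder flask came to 3.44 min of blue minutes, between blue's readings at 3.00 min and 4.00 min, and there the table read 53.7%. That flask gave 52.8% of target, with 47.2% of its starting material left.

(All runs stem from a simulated flask from invented constants, noise included.)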